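## Retrosynthetic overview

1. Locants: ring A is the cyclohexane C1 (isopropyl), C2, C3, C4 (tertiary carbinol with CH2O), C5 (CO2H), C6 (alkenyl side chain); ring B is the same carbocycle with C4=C5 inside a butenolide. The strategic bond is C5–C6.
2. First cut: the CH2O–C(=O) ester between the halves. The ring A diol and the ring B butenolide acid are two oxidation variants of one 4-methylidene diester (A by osmylation at C4; B by epoxidation, E1cB opening and lactonisation onto the C5 ester).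
3. Enabling feature: the CO2H on C5 and the alkenyl group on C6 form the array HO2C–C5–C6–CH=C, a γ,δ-unsaturated acid (Claisen retron). Tying the carboxyl oxygen to the distal alkene carbon gives a ten-membered allylic lactone, and a ketone at C4 (β-keto lactone) activates C5.
4. Key cut: a transannular dianionic Carroll (ester-enolate Claisen) ring contraction, ten to six, forms C5–C6, sets C5 and C6, delivers all side-chain carbons as a dioxanylidene, and leaves a C3=C4 enolate that is trapped as the triflate (handle for the C4 CH2).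
5. Lactone by acylketene capture with a tertiary allylic alcohol (chain from Evans allylation, Takai olefination, addition to 2,2-dimethyl-1,3-dioxan-5-one). Ring order: temporary dioxane (bought) → ten-membered lactone → six-membered carbocycle → butenolide of ring B → esterification of the halves and deprotection.

Key step: step 10

Remark: the configuration is taken from the SMILES (ring A: C1 R, C4 S, C5 S, C6 S; ring B: isopropyl carbon R, side-chain carbon S; both side-chain alkenes E); diphenyldiazomethane is used as a freshly prepared reagent.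

## Route

Step 1
Reactants: 1 (4R)-4-benzyl-3-(3-methylbutanoyl)-1,3-oxazolidin-2-one
Product: 3 (4R)-4-benzyl-3-[(2R)-2-(propan-2-yl)pent-4-enoyl]-1,3-oxazolidin-2-one, via sodium Z-enolate 2 (not isolated)
Conditions: NaN(SiMe3)2, THF, −78 °C; allyl iodide, −78 to −40 °C
Reagents that add atoms: allyl iodide, C=CCI
Why: Evans asymmetric alkylation, in which the chelated Z-enolate is allylated on the face opposite the benzyl group and so sets the isopropyl-bearing centre (later C1 of both rings) as R.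

Step 2
Reactants: 3 (4R)-4-benzyl-3-[(2R)-2-(propan-2-yl)pent-4-enoyl]-1,3-oxazolidin-2-one
Product: 4 (2R)-2-(propan-2-yl)pent-4-en-1-ol
Conditions: LiBH4, MeOH (1 equiv), THF, 0 °C
Reagents that add atoms: none
Why: Reductive cleavage of the imide by hydride should free the primary alcohol without touching the stereocentre or the alkene and returns the auxiliary.

Step 3
Reactants: 4 (2R)-2-(propan-2-yl)pent-4-en-1-ol
Product: 5 (2R)-2-(propan-2-yl)pent-4-enal
Conditions: TEMPO (10 mol %), PhI(OAc)2, CH2Cl2, 23 °C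
Reagents that add atoms: none
Why: Oxoammonium (TEMPO) oxidation is non-basic, so the α-branched aldehyde should form without epimerisation.

Step 4
Reactants: 5 (2R)-2-(propan-2-yl)pent-4-enal
Product: 6 (1E,3R)-1-iodo-3-(propan-2-yl)hexa-1,5-diene
Conditions: CrCl2, CHI3, THF/1,4-dioxane, 0 to 23 °C
Reagents that add atoms: iodoform, IC(I)I
Why: Takai iodo-olefination, which is non-basic and E-selective for α-branched aldehydes, installs the alkene geometry needed for the key step.

Step 5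
Reactants: 6 (1E,3R)-1-iodo-3-(propan-2-yl)hexa-1,5-diene; 7 2,2-dimethyl-1,3-dioxan-5-one
Product: 9 2,2-dimethyl-5-[(1E,3R)-3-(propan-2-yl)hexa-1,5-dien-1-yl]-1,3-dioxan-5-ol, via alkenyllithium 8 (not isolated)
Conditions: t-BuLi (2.1 equiv), Et2O, −78 °C; then 7, −78 to 0 °C; sat. aq NH4Cl work-up
Reagents that add atoms: none
Why: Iodine–lithium exchange proceeds with retention of alkene geometry and 1,2-addition to the symmetric ketone creates no stereocentre, because the carbinol carbon carries two identical CH2O arms.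

Step 6
Reactants: 9 2,2-dimethyl-5-[(1E,3R)-3-(propan-2-yl)hexa-1,5-dien-1-yl]-1,3-dioxan-5-ol
Product: 11 5-[(1E,3R)-6-hydroxy-3-(propan-2-yl)hex-1-en-1-yl]-2,2-dimethyl-1,3-dioxan-5-ol, via B-alkyl-9-BBN adduct 10 (not isolated)
Conditions: 9-BBN (2.2 equiv), THF, 0 to 23 °C; then NaOH, H2O2, 0 °C
Reagents that add atoms: hydrogen peroxide, OO
Why: Anti-Markovnikov hydroboration–oxidation, in which 9-BBN should select the monosubstituted terminal alkene over the hindered internal E-alkene.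

Step 7
Reactants: 11 5-[(1E,3R)-6-hydroxy-3-(propan-2-yl)hex-1-en-1-yl]-2,2-dimethyl-1,3-dioxan-5-ol
Product: 12 (4R,5E)-6-(5-hydroxy-2,2-dimethyl-1,3-dioxan-5-yl)-4-(propan-2-yl)hex-5-enoic acid
Conditions: TEMPO (cat.), NaClO2, NaOCl (cat.), MeCN, phosphate buffer pH 6.7, 35 °C
Reagents that add atoms: sodium chlorite NaClO2, [Na+].[O-]Cl=O
Why: Buffered TEMPO/chlorite oxidation takes the primary alcohol to the acid while the tertiary alcohol cannot be oxidised and the acetonide is kept near neutral pH.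

Step 8
Reactants: 12 (4R,5E)-6-(5-hydroxy-2,2-dimethyl-1,3-dioxan-5-yl)-4-(propan-2-yl)hex-5-enoic acid; 13 2,2-dimethyl-1,3-dioxane-4,6-dione (Meldrum's acid)
Product: 14 5-[(4R,5E)-1-hydroxy-6-(5-hydroxy-2,2-dimethyl-1,3-dioxan-5-yl)-4-(propan-2-yl)hex-5-en-1-ylidene]-2,2-dimethyl-1,3-dioxane-4,6-dione
Conditions: DCC, DMAP, CH2Cl2, 0 to 23 °C
Reagents that add atoms: none
Why: Carbodiimide C-acylation of Meldrum's acid gives the acyl Meldrum's acid (an acylketene precursor that also supplies C5 and its carboxyl carbon), and the hindered tertiary hydroxyl should not compete.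

Step 9
Reactants: 14 5-[(4R,5E)-1-hydroxy-6-(5-hydroxy-2,2-dimethyl-1,3-dioxan-5-yl)-4-(propan-2-yl)hex-5-en-1-ylidene]-2,2-dimethyl-1,3-dioxane-4,6-dione
Product: 16 (13R,14E)-3,3-dimethyl-13-(propan-2-yl)-2,4,7-trioxaspiro[5.9]pentadec-14-ene-8,10-dione, via acylketene 15 (not isolated)
Conditions: toluene, 90 °C, slow addition to high dilution (0.5 mM)
Reagents that add atoms: none
Why: Thermal cycloreversion of the acyl Meldrum's acid (loss of acetone and CO2) gives an acylketene that is captured intramolecularly by the tertiary hydroxyl (acylketene macrolactonisation, a process that tolerates hindered alcohols), with the gem-disubstituted carbinol carbon and high dilution favouring the ten-membered ring.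

Step 10
Reactants: 16 (13R,14E)-3,3-dimethyl-13-(propan-2-yl)-2,4,7-trioxaspiro[5.9]pentadec-14-ene-8,10-dione
Product: 19 (1S,5R,6S)-6-[(2,2-dimethyl-1,3-dioxan-5-ylidene)methyl]-5-(propan-2-yl)-2-[(trifluoromethanesulfonyl)oxy]cyclohex-2-ene-1-carboxylic acid, via dilithium dienolate 17 (not isolated), via dilithium enolate carboxylate 18 (not isolated)
Conditions: LiN(iPr)2 (2.3 equiv), THF, −78 °C, then 23 to 40 °C; −78 °C, PhNTf2, to 0 °C; cold 0.5 M HCl work-up
Reagents that add atoms: N-phenylbis(trifluoromethanesulfonimide), O=S(=O)(N(c1ccccc1)S(=O)(=O)C(F)(F)F)C(F)(F)F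
Why: Proposed new method: double deprotonation of the β-keto lactone (C5–H, then C3–H) gives a lithium-chelated dienolate whose ester-enolate carbon C5 and allylic terminus C6 face each other across the ten-membered ring, so a charge-accelerated [3,3] shift (Carroll-type ester-enolate Claisen) forms C5–C6 and breaks the allylic C–O bond; the closest known reactions are the dianionic Carroll rearrangement of open-chain allyl β-keto esters, the Ireland–Claisen ring contraction of macrolactones and the Cope rearrangement of (E,E)-cyclodeca-1,5-dienes. The six-membered carbocycle closes transannularly and suprafacially on both three-atom components through a chair-like Claisen array fused to the forming ring, a contraction from ten to six in which the O–C(=O) unit is pushed out as the exocyclic carboxylate. C6 is controlled by the existing C1 centre, whose isopropyl group sits equatorial in the forming ring and places the (E)-alkenyl terminus trans to it; C5 is controlled by the enolate geometry, because lithium chelation between the two enolate oxygens holds the ring oxygen anti to C4, so that with the (E)-alkene only the all-equatorial, trans-decalin-like transition state is open and the carboxylate ends up trans to the side chain. The step needs the sigmatropic shift to outrun fragmentation of the ester enolate to an acylketene and needs this E,E-type geometry; the chelated dianion, the E-alkene from step 4 and the spiro carbinol carbon (whose two identical CH2O arms also exclude alkene isomers in the product) should secure both. The second enolate (C3=C4–OLi) survives the shift on the side of the ketone away from C5 and is trapped as the triflate, so no β-keto acid is ever formed (no decarboxylation) and C4 is marked for the one-carbon coupling of step 11.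

Step 11
Reactants: 19 (1S,5R,6S)-6-[(2,2-dimethyl-1,3-dioxan-5-ylidene)methyl]-5-(propan-2-yl)-2-[(trifluoromethanesulfonyl)oxy]cyclohex-2-ene-1-carboxylic acid
Product: 21 (1S,2S,3R)-2-[3-hydroxy-2-(hydroxymethyl)prop-1-en-1-yl]-6-methylidene-3-(propan-2-yl)cyclohexane-1-carboxylic acid, via allylsilane acid 20 (not isolated)
Conditions: Me3SiCH2MgCl (3.5 equiv), Pd(PPh3)4 (5 mol %), THF, 0 to 23 °C; then 1 M HCl, THF/H2O, 23 °C
Reagents that add atoms: (trimethylsilyl)methylmagnesium chloride, C[Si](C)(C)C[Mg]Cl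
Why: Kumada coupling of the alkenyl triflate gives an allylsilane whose acid-induced protodesilylation (proton to C3, loss of silicon, SE2') moves the double bond to the exocyclic position without touching C5, which is protected from epimerisation as the carboxylate during coupling, while the same acid hydrolyses the acetonide.

Step 12
Reactants: 21 (1S,2S,3R)-2-[3-hydroxy-2-(hydroxymethyl)prop-1-en-1-yl]-6-methylidene-3-(propan-2-yl)cyclohexane-1-carboxylic acid
Product: 22 (1S,2S,3R)-2-[(1E)-2-formyl-3-hydroxyprop-1-en-1-yl]-6-methylidene-3-(propan-2-yl)cyclohexane-1-carboxylic acid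
Conditions: TEMPO (10 mol %), PhI(OAc)2 (1.05 equiv), CH2Cl2, 0 °C
Reagents that add atoms: none
Why: Sterically governed oxoammonium mono-oxidation should take the less hindered hydroxymethyl group (the one trans to the ring), and the resulting (E)-2-(hydroxymethyl)enal is also the thermodynamically preferred isomer, which fixes the side-chain geometry.

Step 13
Reactants: 22 (1S,2S,3R)-2-[(1E)-2-formyl-3-hydroxyprop-1-en-1-yl]-6-methylidene-3-(propan-2-yl)cyclohexane-1-carboxylic acid
Product: 24 diphenylmethyl (1S,2S,3R)-2-{(1E)-2-[(diphenylmethoxy)carbonyl]-3-hydroxyprop-1-en-1-yl}-6-methylidene-3-(propan-2-yl)cyclohexane-1-carboxylate, via diacid 23 (not isolated)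
Conditions: NaClO2, NaH2PO4, 2-methylbut-2-ene, t-BuOH/H2O, 0 to 23 °C; then Ph2CN2 (2.3 equiv), CH2Cl2, 23 °C
Reagents that add atoms: sodium chlorite NaClO2, [Na+].[O-]Cl=O; diphenyldiazomethane, [N-]=[N+]=C(c1ccccc1)c1ccccc1
Why: Pinnick oxidation converts the enal to the acid without alkene isomerisation (the scavenger protects the methylidene group), and diphenyldiazomethane esterifies both acids under neutral conditions that cannot conjugate the β,γ-unsaturated ester.

Step 14
Reactants: 24 diphenylmethyl (1S,2S,3R)-2-{(1E)-2-[(diphenylmethoxy)carbonyl]-3-hydroxyprop-1-en-1-yl}-6-methylidene-3-(propan-2-yl)cyclohexane-1-carboxylate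
Product: 25 diphenylmethyl (1S,2S,3R)-2-{(1E)-3-[(tert-butyldiphenylsilyl)oxy]-2-[(diphenylmethoxy)carbonyl]prop-1-en-1-yl}-6-methylidene-3-(propan-2-yl)cyclohexane-1-carboxylate
Conditions: TBDPSCl, imidazole, CH2Cl2, 0 to 23 °C
Reagents that add atoms: tert-butyl(chloro)diphenylsilane, CC(C)(C)[Si](Cl)(c1ccccc1)c1ccccc1
Why: Silylation of the primary allylic alcohol gives an ether that should survive the later trifluoroacetic acid steps and keeps this hydroxyl out of the esterification.

Step 15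
Reactants: 25 diphenylmethyl (1S,2S,3R)-2-{(1E)-3-[(tert-butyldiphenylsilyl)oxy]-2-[(diphenylmethoxy)carbonyl]prop-1-en-1-yl}-6-methylidene-3-(propan-2-yl)cyclohexane-1-carboxylate
Product: 26 diphenylmethyl (1S,2S,3R,6S)-2-{(1E)-3-[(tert-butyldiphenylsilyl)oxy]-2-[(diphenylmethoxy)carbonyl]prop-1-en-1-yl}-6-hydroxy-6-(hydroxymethyl)-3-(propan-2-yl)cyclohexane-1-carboxylate
Conditions: OsO4 (5 mol %), NMO, acetone/H2O, 0 °C
Reagents that add atoms: 4-methylmorpholine N-oxide, C[N+]1([O-])CCOCC1; water, O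
Why: Catalytic osmium tetroxide dihydroxylation should attack only the electron-rich methylidene group (not the enoate) and from the equatorial face, away from the axial hydrogens on C2 and C6 of the all-equatorial chair, which sets C4 with equatorial OH and axial CH2OH cis to the C5 ester.

Step 16
Reactants: 25 diphenylmethyl (1S,2S,3R)-2-{(1E)-3-[(tert-butyldiphenylsilyl)oxy]-2-[(diphenylmethoxy)carbonyl]prop-1-en-1-yl}-6-methylidene-3-(propan-2-yl)cyclohexane-1-carboxylate
Product: 27 diphenylmethyl (4S,5S,6R)-5-{(1E)-3-[(tert-butyldiphenylsilyl)oxy]-2-[(diphenylmethoxy)carbonyl]prop-1-en-1-yl}-6-(propan-2-yl)-1-oxaspiro[2.5]octane-4-carboxylate (both spiro-carbon epimers)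
Conditions: mCPBA, NaHCO3, CH2Cl2, 0 °C
Reagents that add atoms: 3-chloroperoxybenzoic acid, OOC(=O)c1cccc(Cl)c1
Why: Prilezhaev epoxidation is selective for the 1,1-disubstituted alkene over the electron-poor enoate, and the configuration of the new spiro centre is irrelevant because it becomes sp2 in the next step.

Step 17
Reactants: 27 diphenylmethyl (4S,5S,6R)-5-{(1E)-3-[(tert-butyldiphenylsilyl)oxy]-2-[(diphenylmethoxy)carbonyl]prop-1-en-1-yl}-6-(propan-2-yl)-1-oxaspiro[2.5]octane-4-carboxylate (both spiro-carbon epimers)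
Product: 28 diphenylmethyl (2E)-2-{[(tert-butyldiphenylsilyl)oxy]methyl}-3-[(4S,5R)-3-oxo-5-(propan-2-yl)-1,3,4,5,6,7-hexahydro-2-benzofuran-4-yl]prop-2-enoate
Conditions: DBU, toluene, 23 to 40 °C
Reagents that add atoms: none
Why: E1cB opening of the β,γ-epoxy ester gives a γ-alkoxide on a tetrasubstituted enoate, held cis to the C5 ester by the ring, which lactonises to the butenolide of ring B with loss of diphenylmethanol.

Step 18
Reactants: 28 diphenylmethyl (2E)-2-{[(tert-butyldiphenylsilyl)oxy]methyl}-3-[(4S,5R)-3-oxo-5-(propan-2-yl)-1,3,4,5,6,7-hexahydro-2-benzofuran-4-yl]prop-2-enoate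
Product: 29 (2E)-2-{[(tert-butyldiphenylsilyl)oxy]methyl}-3-[(4S,5R)-3-oxo-5-(propan-2-yl)-1,3,4,5,6,7-hexahydro-2-benzofuran-4-yl]prop-2-enoic acid
Conditions: TFA, anisole, CH2Cl2, 0 °C
Reagents that add atoms: none
Why: Acidolysis of the benzhydryl ester (cation captured by anisole) frees the side-chain acid while the silyl ether and the butenolide should persist.

Step 19
Reactants: 26 diphenylmethyl (1S,2S,3R,6S)-2-{(1E)-3-[(tert-butyldiphenylsilyl)oxy]-2-[(diphenylmethoxy)carbonyl]prop-1-en-1-yl}-6-hydroxy-6-(hydroxymethyl)-3-(propan-2-yl)cyclohexane-1-carboxylate; 29 (2E)-2-{[(tert-butyldiphenylsilyl)oxy]methyl}-3-[(4S,5R)-3-oxo-5-(propan-2-yl)-1,3,4,5,6,7-hexahydro-2-benzofuran-4-yl]prop-2-enoic acid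
Product: 30 bis(benzhydryl) ester bis(tert-butyldiphenylsilyl) ether of the target (ester of the primary hydroxyl of 26 with acid 29)
Conditions: 2-methyl-6-nitrobenzoic anhydride, DMAP, Et3N, CH2Cl2, 23 °C
Reagents that add atoms: none
Why: Shiina esterification through the mixed anhydride should acylate the primary hydroxyl selectively, since the tertiary hydroxyl is too hindered to react.

Step 20
Reactants: 30 bis(benzhydryl) ester bis(tert-butyldiphenylsilyl) ether of the target
Product: 32 (1S,2S,3R,6S)-2-[(1E)-2-carboxy-3-hydroxyprop-1-en-1-yl]-6-hydroxy-6-{[((2E)-2-(hydroxymethyl)-3-[(4S,5R)-3-oxo-5-(propan-2-yl)-1,3,4,5,6,7-hexahydro-2-benzofuran-4-yl]prop-2-enoyl)oxy]methyl}-3-(propan-2-yl)cyclohexane-1-carboxylic acid (CNP0071646.2), via bis-silyl diacid 31 (not isolated)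
Conditions: TFA, anisole, CH2Cl2, 0 °C; evaporate; HF·pyridine, THF/pyridine, 0 to 23 °C
Reagents that add atoms: none
Why: Acidolysis removes both benzhydryl esters and fluoride then cleaves both silyl ethers, conditions under which the inter-half ester, the butenolide and the tertiary alcohol should survive.

## Compound list

1 | (4R)-4-benzyl-3-(3-methylbutanoyl)-1,3-oxazolidin-2-one | CC(C)CC(=O)N1C(=O)OC[C@H]1Cc1ccccc1 | starting material
2 | sodium (Z)-enolate of 1 | CC(C)/C=C(\[O-])N1C(=O)OC[C@H]1Cc1ccccc1.[Na+] | intermediate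
3 | (4R)-4-benzyl-3-[(2R)-2-(propan-2-yl)pent-4-enoyl]-1,3-oxazolidin-2-one | CC(C)[C@H](C(=O)N1C(=O)OC[C@H]1Cc1ccccc1)CC=C | intermediate
4 | (2R)-2-(propan-2-yl)pent-4-en-1-ol | CC(C)[C@H](CO)CC=C | intermediate
5 | (2R)-2-(propan-2-yl)pent-4-enal | CC(C)[C@H](C=O)CC=C | intermediate
6 | (1E,3R)-1-iodo-3-(propan-2-yl)hexa-1,5-diene | CC(C)[C@H](/C=C/I)CC=C | intermediate
7 | 2,2-dimethyl-1,3-dioxan-5-one | CC1(C)OCC(=O)CO1 | starting material
8 | [(1E,3R)-3-(propan-2-yl)hexa-1,5-dien-1-yl]lithium | CC(C)[C@H](/C=C/[Li])CC=C | intermediate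
9 | 2,2-dimethyl-5-[(1E,3R)-3-(propan-2-yl)hexa-1,5-dien-1-yl]-1,3-dioxan-5-ol | CC(C)[C@H](/C=C/C1(O)COC(C)(C)OC1)CC=C | intermediate
10 | 9-[(4R,5E)-6-(5-hydroxy-2,2-dimethyl-1,3-dioxan-5-yl)-4-(propan-2-yl)hex-5-en-1-yl]-9-borabicyclo[3.3.1]nonane | CC(C)[C@H](/C=C/C1(O)COC(C)(C)OC1)CCCB1C2CCCC1CCC2 | intermediate
11 | 5-[(1E,3R)-6-hydroxy-3-(propan-2-yl)hex-1-en-1-yl]-2,2-dimethyl-1,3-dioxan-5-ol | CC(C)[C@H](/C=C/C1(O)COC(C)(C)OC1)CCCO | intermediate
12 | (4R,5E)-6-(5-hydroxy-2,2-dimethyl-1,3-dioxan-5-yl)-4-(propan-2-yl)hex-5-enoic acid | CC(C)[C@H](/C=C/C1(O)COC(C)(C)OC1)CCC(=O)O | intermediate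
13 | 2,2-dimethyl-1,3-dioxane-4,6-dione (Meldrum's acid) | CC1(C)OC(=O)CC(=O)O1 | starting material
14 | 5-[(4R,5E)-1-hydroxy-6-(5-hydroxy-2,2-dimethyl-1,3-dioxan-5-yl)-4-(propan-2-yl)hex-5-en-1-ylidene]-2,2-dimethyl-1,3-dioxane-4,6-dione | CC(C)[C@H](/C=C/C1(O)COC(C)(C)OC1)CCC(O)=C1C(=O)OC(C)(C)OC1=O | intermediate
15 | (6R,7E)-8-(5-hydroxy-2,2-dimethyl-1,3-dioxan-5-yl)-6-(propan-2-yl)octa-1,7-diene-1,3-dione (acylketene) | CC(C)[C@H](/C=C/C1(O)COC(C)(C)OC1)CCC(=O)C=C=O | intermediate
16 | (13R,14E)-3,3-dimethyl-13-(propan-2-yl)-2,4,7-trioxaspiro[5.9]pentadec-14-ene-8,10-dione | CC(C)[C@H]1CCC(=O)CC(=O)OC2(COC(C)(C)OC2)/C=C/1 | intermediate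
17 | dilithium 8,10-dienolate of 16 | CC(C)[C@H]1C/C=C(/[O-])\C=C(/[O-])\OC2(COC(C)(C)OC2)/C=C/1.[Li+].[Li+] | intermediate
18 | dilithium (1S,5R,6S)-6-[(2,2-dimethyl-1,3-dioxan-5-ylidene)methyl]-2-oxido-5-(propan-2-yl)cyclohex-2-ene-1-carboxylate | CC(C)[C@H]1CC=C([O-])[C@@H](C(=O)[O-])[C@@H]1C=C1COC(C)(C)OC1.[Li+].[Li+] | intermediate
19 | (1S,5R,6S)-6-[(2,2-dimethyl-1,3-dioxan-5-ylidene)methyl]-5-(propan-2-yl)-2-[(trifluoromethanesulfonyl)oxy]cyclohex-2-ene-1-carboxylic acid | CC(C)[C@H]1CC=C(OS(=O)(=O)C(F)(F)F)[C@@H](C(=O)O)[C@@H]1C=C1COC(C)(C)OC1 | intermediate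
20 | (1S,5R,6S)-6-[(2,2-dimethyl-1,3-dioxan-5-ylidene)methyl]-5-(propan-2-yl)-2-[(trimethylsilyl)methyl]cyclohex-2-ene-1-carboxylic acid | CC(C)[C@H]1CC=C(C[Si](C)(C)C)[C@@H](C(=O)O)[C@@H]1C=C1COC(C)(C)OC1 | intermediate
21 | (1S,2S,3R)-2-[3-hydroxy-2-(hydroxymethyl)prop-1-en-1-yl]-6-methylidene-3-(propan-2-yl)cyclohexane-1-carboxylic acid | CC(C)[C@H]1CCC(=C)[C@@H](C(=O)O)[C@@H]1C=C(CO)CO | intermediate
22 | (1S,2S,3R)-2-[(1E)-2-formyl-3-hydroxyprop-1-en-1-yl]-6-methylidene-3-(propan-2-yl)cyclohexane-1-carboxylic acid | CC(C)[C@H]1CCC(=C)[C@@H](C(=O)O)[C@@H]1/C=C(\CO)C=O | intermediate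
23 | (1S,2S,3R)-2-[(1E)-2-carboxy-3-hydroxyprop-1-en-1-yl]-6-methylidene-3-(propan-2-yl)cyclohexane-1-carboxylic acid | CC(C)[C@H]1CCC(=C)[C@@H](C(=O)O)[C@@H]1/C=C(\CO)C(=O)O | intermediate
24 | diphenylmethyl (1S,2S,3R)-2-{(1E)-2-[(diphenylmethoxy)carbonyl]-3-hydroxyprop-1-en-1-yl}-6-methylidene-3-(propan-2-yl)cyclohexane-1-carboxylate | CC(C)[C@H]1CCC(=C)[C@@H](C(=O)OC(c2ccccc2)c2ccccc2)[C@@H]1/C=C(\CO)C(=O)OC(c1ccccc1)c1ccccc1 | intermediate
25 | diphenylmethyl (1S,2S,3R)-2-{(1E)-3-[(tert-butyldiphenylsilyl)oxy]-2-[(diphenylmethoxy)carbonyl]prop-1-en-1-yl}-6-methylidene-3-(propan-2-yl)cyclohexane-1-carboxylate | CC(C)[C@H]1CCC(=C)[C@@H](C(=O)OC(c2ccccc2)c2ccccc2)[C@@H]1/C=C(\CO[Si](c1ccccc1)(c1ccccc1)C(C)(C)C)C(=O)OC(c1ccccc1)c1ccccc1 | intermediate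
26 | diphenylmethyl (1S,2S,3R,6S)-2-{(1E)-3-[(tert-butyldiphenylsilyl)oxy]-2-[(diphenylmethoxy)carbonyl]prop-1-en-1-yl}-6-hydroxy-6-(hydroxymethyl)-3-(propan-2-yl)cyclohexane-1-carboxylate | CC(C)[C@H]1CC[C@@](O)(CO)[C@@H](C(=O)OC(c2ccccc2)c2ccccc2)[C@@H]1/C=C(\CO[Si](c1ccccc1)(c1ccccc1)C(C)(C)C)C(=O)OC(c1ccccc1)c1ccccc1 | intermediate
27 | diphenylmethyl (4S,5S,6R)-5-{(1E)-3-[(tert-butyldiphenylsilyl)oxy]-2-[(diphenylmethoxy)carbonyl]prop-1-en-1-yl}-6-(propan-2-yl)-1-oxaspiro[2.5]octane-4-carboxylate (both spiro-carbon epimers) | CC(C)[C@H]1CCC2(CO2)[C@@H](C(=O)OC(c3ccccc3)c3ccccc3)[C@@H]1/C=C(\CO[Si](c1ccccc1)(c1ccccc1)C(C)(C)C)C(=O)OC(c1ccccc1)c1ccccc1 | intermediate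
28 | diphenylmethyl (2E)-2-{[(tert-butyldiphenylsilyl)oxy]methyl}-3-[(4S,5R)-3-oxo-5-(propan-2-yl)-1,3,4,5,6,7-hexahydro-2-benzofuran-4-yl]prop-2-enoate | CC(C)[C@H]1CCC2=C(C(=O)OC2)[C@@H]1/C=C(\CO[Si](c1ccccc1)(c1ccccc1)C(C)(C)C)C(=O)OC(c1ccccc1)c1ccccc1 | intermediate
29 | (2E)-2-{[(tert-butyldiphenylsilyl)oxy]methyl}-3-[(4S,5R)-3-oxo-5-(propan-2-yl)-1,3,4,5,6,7-hexahydro-2-benzofuran-4-yl]prop-2-enoic acid | CC(C)[C@H]1CCC2=C(C(=O)OC2)[C@@H]1/C=C(\CO[Si](c1ccccc1)(c1ccccc1)C(C)(C)C)C(=O)O | intermediate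
30 | bis(benzhydryl) ester bis(tert-butyldiphenylsilyl) ether of the target | CC(C)[C@H]1CC[C@@](O)(COC(=O)/C(=C/[C@H]2C3=C(CC[C@@H]2C(C)C)COC3=O)CO[Si](c2ccccc2)(c2ccccc2)C(C)(C)C)[C@@H](C(=O)OC(c2ccccc2)c2ccccc2)[C@@H]1/C=C(\CO[Si](c1ccccc1)(c1ccccc1)C(C)(C)C)C(=O)OC(c1ccccc1)c1ccccc1 | intermediate
31 | bis(tert-butyldiphenylsilyl) ether of the target (free diacid) | CC(C)[C@H]1CC[C@@](O)(COC(=O)/C(=C/[C@H]2C3=C(CC[C@@H]2C(C)C)COC3=O)CO[Si](c2ccccc2)(c2ccccc2)C(C)(C)C)[C@@H](C(=O)O)[C@@H]1/C=C(\CO[Si](c1ccccc1)(c1ccccc1)C(C)(C)C)C(=O)O | intermediate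
32 | CNP0071646.2, (1S,2S,3R,6S)-2-[(1E)-2-carboxy-3-hydroxyprop-1-en-1-yl]-6-hydroxy-6-{[((2E)-2-(hydroxymethyl)-3-[(4S,5R)-3-oxo-5-(propan-2-yl)-1,3,4,5,6,7-hexahydro-2-benzofuran-4-yl]prop-2-enoyl)oxy]methyl}-3-(propan-2-yl)cyclohexane-1-carboxylic acid | CC(C)[C@H]1CC[C@@](O)(COC(=O)/C(=C/[C@H]2C3=C(CC[C@@H]2C(C)C)COC3=O)CO)[C@@H](C(=O)O)[C@@H]1/C=C(\CO)C(=O)O | target

## Step count and risks

Total step count: 20. Longest linear sequence: 19 steps (steps 1 to 14, then steps 16 to 18 through the ring B acid 29, then steps 19 and 20). Step 15 is a one-step side branch from 25 that supplies the ring A diol 26 for the coupling in step 19.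

Step 10 (Proposed new method). The dilithium dienolate may fragment to an acylketene and the tertiary alkoxide, or shuffle protons, faster than it rearranges, and a boat-like or cis-fused array would give the C5/C6 epimers. The fallback uses known chemistry and sets out from lactone 16. Silylation of the dienolate (LiN(iPr)2, 2.2 equiv, Me3SiCl, THF, −78 °C) should give (13R,14E)-3,3-dimethyl-13-(propan-2-yl)-8,10-bis[(trimethylsilyl)oxy]-2,4,7-trioxaspiro[5.9]pentadeca-8,10,14-triene F1. Warming this in toluene (60 to 80 °C) runs the neutral Ireland–Claisen ring contraction of a macrolactone silyl ketene acetal and should give trimethylsilyl (1S,5R,6S)-6-[(2,2-dimethyl-1,3-dioxan-5-ylidene)methyl]-5-(propan-2-yl)-2-[(trimethylsilyl)oxy]cyclohex-2-ene-1-carboxylate F2. MeLi (2.2 equiv, THF, 0 °C) then cleaves both silyl groups to the dilithium species 18, and PhNTf2 gives 19, where the route is rejoined.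

Step 9. The acylketene may be captured intermolecularly (dimers, oligomers) instead of closing onto the hindered tertiary hydroxyl, or the lactone may undergo a thermal Carroll shift with loss of CO2 at the temperature of ketene generation. The fallback moves the ring closure to a C–C bond and sets out from diol 11. TEMPO/PhI(OAc)2 in CH2Cl2 should give (4R,5E)-6-(5-hydroxy-2,2-dimethyl-1,3-dioxan-5-yl)-4-(propan-2-yl)hex-5-enal F3. Bromoacetyl bromide and pyridine acylate the tertiary alcohol to 2,2-dimethyl-5-[(1E,3R)-6-oxo-3-(propan-2-yl)hex-1-en-1-yl]-1,3-dioxan-5-yl bromoacetate F4. SmI2 in THF at high dilution closes the ten-membered ring by an intramolecular Reformatsky reaction to (13R,14E)-10-hydroxy-3,3-dimethyl-13-(propan-2-yl)-2,4,7-trioxaspiro[5.9]pentadec-14-en-8-one F5 (carbinol epimers). Dess–Martin oxidation returns to 16.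

Step 15. Osmylation may occur on the axial face and give the C4 epimer, and the new primary hydroxyl may lactonise onto the neighbouring benzhydryl ester. The fallback uses the opposite facial demand and sets out from 25. mCPBA (as in step 16) should attack mainly axially, the usual preference of peracids on methylidenecyclohexanes, and give the axial-oxygen epoxide diphenylmethyl (3R,4S,5S,6R)-5-{(1E)-3-[(tert-butyldiphenylsilyl)oxy]-2-[(diphenylmethoxy)carbonyl]prop-1-en-1-yl}-6-(propan-2-yl)-1-oxaspiro[2.5]octane-4-carboxylate F6. Dilute HClO4 in THF/H2O at 0 °C then opens it at the tertiary carbon with inversion, which delivers diol 26.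

Further compounds
F1 | step 10 | (13R,14E)-3,3-dimethyl-13-(propan-2-yl)-8,10-bis[(trimethylsilyl)oxy]-2,4,7-trioxaspiro[5.9]pentadeca-8,10,14-triene | CC(C)[C@H]1C/C=C(/O[Si](C)(C)C)\C=C(/O[Si](C)(C)C)\OC2(COC(C)(C)OC2)/C=C/1
F2 | step 10 | trimethylsilyl (1S,5R,6S)-6-[(2,2-dimethyl-1,3-dioxan-5-ylidene)methyl]-5-(propan-2-yl)-2-[(trimethylsilyl)oxy]cyclohex-2-ene-1-carboxylate | CC(C)[C@H]1CC=C(O[Si](C)(C)C)[C@@H](C(=O)O[Si](C)(C)C)[C@@H]1C=C1COC(C)(C)OC1
F3 | step 9 | (4R,5E)-6-(5-hydroxy-2,2-dimethyl-1,3-dioxan-5-yl)-4-(propan-2-yl)hex-5-enal | CC(C)[C@H](/C=C/C1(O)COC(C)(C)OC1)CCC=O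
F4 | step 9 | 2,2-dimethyl-5-[(1E,3R)-6-oxo-3-(propan-2-yl)hex-1-en-1-yl]-1,3-dioxan-5-yl bromoacetate | CC(C)[C@H](/C=C/C1(OC(=O)CBr)COC(C)(C)OC1)CCC=O
F5 | step 9 | (13R,14E)-10-hydroxy-3,3-dimethyl-13-(propan-2-yl)-2,4,7-trioxaspiro[5.9]pentadec-14-en-8-one (carbinol epimers) | CC(C)[C@H]1CCC(O)CC(=O)OC2(COC(C)(C)OC2)/C=C/1
F6 | step 15 | diphenylmethyl (3R,4S,5S,6R)-5-{(1E)-3-[(tert-butyldiphenylsilyl)oxy]-2-[(diphenylmethoxy)carbonyl]prop-1-en-1-yl}-6-(propan-2-yl)-1-oxaspiro[2.5]octane-4-carboxylate | CC(C)[C@H]1CC[C@]2(CO2)[C@@H](C(=O)OC(c3ccccc3)c3ccccc3)[C@@H]1/C=C(\CO[Si](c1ccccc1)(c1ccccc1)C(C)(C)C)C(=O)OC(c1ccccc1)c1ccccc1
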